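The data are simulated with constants of no real substance, noise included.

The product in the violet run climbs and then flattens, with 69.1% of the violet charge not in it at 22 h, so how far it climbs is the thing to watch.

| setting | violet | teal | amber | grey | red |
|---|---|---|---|---|---|
| starting material | 0.200 M | 0.0800 M | 0.200 M | 0.200 M | 0.100 M |
| coupling partner | 0.400 M | 0.280 M | 0.400 M | 1.20 M | 0.400 M |
| free catalyst | 0.00200 M | 0.00200 M | 0.00300 M | 0.00200 M | 0.00600 M |
| time |  |  |  |  | 22 h |

| violet run: time / h | violet run: [product] / M | teal run: time / h | teal run: [product] / M | amber run: time / h | amber run: [product] / M | grey run: time / h | grey run: [product] / M |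
|---|---|---|---|---|---|---|---|
| 1.3 | 0.0064 | 1.3 | 0.0045 | 1.3 | 0.0095 | 1.3 | 0.0074 |
| 3.8 | 0.0178 | 3.8 | 0.0132 | 3.8 | 0.0265 | 3.8 | 0.0213 |
| 7.3 | 0.0327 | 7.3 | 0.0235 | 7.3 | 0.0498 | 7.3 | 0.0389 |
| 11 | 0.0452 | 11 | 0.0305 | 11 | 0.0664 | 11 | 0.0529 |
| 16 | 0.0563 | 16 | 0.0337 | 16 | 0.0762 | 16 | 0.0606 |
| 22 | 0.0619 | 22 | 0.0359 | 22 | 0.0785 | 22 | 0.0644 |

(standard deviation of a reading: 6 × 10⁻⁴ M)

1. the exponent of [free catalyst] in the starting rate at the charge of the violet run (at the point where two percent of the starting material have become product)
2. the exponent of [starting material] in the starting rate at the charge of the violet run (at the point where two percent of the starting material have become product) (one fixed amount of product, the same in the runs compared)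
3. product in the red run at 22 h, as a share of the starting material charged

- Overall: starting material + coupling partner -> product, with free catalyst as catalyst.
- Constant volume, constant temperature.
- Bound and free are read together.
- "The second partner" is coupling partner.
- An order is taken over about fifteen percent of the charge, up and down.

My reckoning starts from an assumption: what is not product at 22 h left by a side route, and any starting material still unreacted then is counted with it. Divide that by the product, both gathered over the same hours, and time drops out. This leak ratio is then a ratio of two rates. Multiply it by the early rate of product, read at 3.8 h as a share of the charge per hour, and you have a leak rate.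

Violet: early rate 0.0234 /h, leak ratio 2.23, leak rate 0.0523 /h

Teal: early rate 0.0434 /h, leak ratio 1.23, leak rate 0.0533 /h

Amber: early rate 0.0349 /h, leak ratio 1.55, leak rate 0.0540 /h

Grey: early rate 0.0280 /h, leak ratio 2.11, leak rate 0.0590 /h

The leak ratios spread from 1.23 to 2.23, yet the leak rates stay between 0.0523 /h and 0.0590 /h. So I take the share that becomes product as early rate over early rate plus leak rate.

The forecast gives 1 (0.85 to 1.1) for the catalyst order, 0.18 (0.07 to 0.32) for the starting-material order, and 75% (58% to 92%) for the red run, reading the flattening as “so the catalyst dies”.

I read it as a leak instead, but I borrow its starting-material order. Amber's early rate over violet's is 1.49 for a catalyst ratio of 1.50, so I scale the rate with catalyst.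

Red from violet: early rate 0.124 /h, share 70.4%

The weak link is violet itself: its last interval adds 0.00560 M, more than amber's 0.00230 M. So I carry amber's figure instead, the share of the charge per hour going elsewhere than product.

Red from amber: early rate 0.123 /h, share 69.5%

I commit to 69.5%, lower than the forecast's 75%.

The flask gives a catalyst order of 1.0, a starting-material order of 0.15, and 68.6% of the starting material as product in the red run at 22 h.

    free catalyst + starting material → catalyst-substrate complex (102.2 /M/h)
    catalyst-substrate complex + coupling partner → loaded catalyst (28.33 /M/h)
    loaded catalyst → product + free catalyst (4.068 /h)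
    free catalyst + product → spent catalyst + product (2.783 /M/h)
    starting material → decomposed substrate (0.09900 /h)

With my early rate, the red share of 68.6% corresponds to a leak rate of 0.0563 /h, beside the carried 0.0540 /h. The loss of starting material to decomposed substrate is the main reason the red run falls short: the red run without that step gives 95.6% instead of 68.6%, whereas removing the loss of free catalyst to spent catalyst gives 71.1%. In the red run without decomposition, the same reckoning gives a leak rate of 0.00566 /h.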